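**Assumption on stereochemistry:** the SMILES decodes to (1R,2S) with two identical substituents. This is the cis, meso 1,2-disubstituted cyclobutane, which is achiral. There is therefore no enantiomer to select, and the stereochemical task is clean cis relative configuration. The trans isomer is cardopatine.

## Retrosynthetic overview
1. Disconnect both C(sp)–C(thienyl) bonds by double Negishi alkynylation. This gives a cis-1,2-diethynylcyclobutane dianion equivalent and 2 × 5-bromo-2,2'-bithiophene.
2. The diacetylide comes from cis-1,2-bis(2,2-dibromovinyl)cyclobutane, and that from the cis-1,2-dicarbaldehyde (Corey–Fuchs).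
3. The dialdehyde comes from the cis-diol, and the diol from commercial cis-cyclobutane-1,2-dicarboxylic anhydride.
4. No ring is formed in the route. The cyclobutane is bought with cis geometry locked by the bicyclic anhydride, and all four thiophenes are bought as the bithiophene.

## Route

**Step 1**
Reactants: 1, cis-cyclobutane-1,2-dicarboxylic anhydride [(1R,5S)-3-oxabicyclo[3.2.0]heptane-2,4-dione, meso]
Product: 2, cis-1,2-bis(hydroxymethyl)cyclobutane [(1R,2S), meso]
Conditions: LiAlH4 (2.5 equiv), THF, 0 °C → reflux, 3 h; Fieser work-up, no aqueous extraction because the diol is water soluble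
Reagents that add atoms: none
Why: Hydride reduction of the cyclic anhydride (via the lactone) touches only the carbonyl carbons, so the purchased cis relationship of both stereocentres carries through unchanged.

**Step 2**
Reactants: 2, cis-1,2-bis(hydroxymethyl)cyclobutane
Product: 3, cis-cyclobutane-1,2-dicarbaldehyde [(1R,2S), meso]
Conditions: (COCl)2 (2.6 equiv), DMSO (5.5 equiv), CH2Cl2, −78 °C; iPr2NEt (8 equiv), −78 → −30 °C; cold pH 7 buffer quench; dried solution concentrated cold and used at once without chromatography
Reagents that add atoms: none
Why: In the Swern oxidation both hydroxyls become alkoxysulfonium ions before base is added, which avoids the lactol-to-lactone path typical of 1,4-diols, and the low temperature, hindered base and buffered quench suppress α-epimerisation to the trans dialdehyde.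

**Step 3**
Reactants: 3, cis-cyclobutane-1,2-dicarbaldehyde; 4, carbon tetrabromide
Product: 5, cis-1,2-bis(2,2-dibromovinyl)cyclobutane [(1R,2S), meso]
Conditions: CBr4 (4.4 equiv), PPh3 (8.8 equiv), CH2Cl2, 0 °C, 15 min; then 3 and 2,6-lutidine (2 equiv), −20 → 0 °C, 1 h; pentane trituration and short silica plug, kept below 35 °C; check cis/trans ratio by 1H NMR
Reagents that add atoms: carbon tetrabromide, BrC(Br)(Br)Br (supplies each =CBr2 unit)
Why: In the Ramirez/Corey–Fuchs dibromo-olefination the non-basic ylide Ph3P=CBr2 undergoes Wittig reaction with both aldehydes faster than they enolise, with lutidine scavenging HBr/Ph3PBr2, and the ring C–H bonds are then only allylic and configurationally stable.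

**Step 4**
Reactants: 5, cis-1,2-bis(2,2-dibromovinyl)cyclobutane; 6, 5-bromo-2,2'-bithiophene (2.2 equiv)
Product: 7, isocardopatine, cis-1,2-bis[(2,2'-bithiophen-5-yl)ethynyl]cyclobutane [(1R,2S), meso]
Conditions: n-BuLi (4.2 equiv), THF, −78 °C, 1 h → 0 °C; anhydrous ZnBr2 (2.6 equiv), THF, 0 °C, 30 min; then 6 and Pd(PPh3)4 (5 mol %), 50 °C, 8 h, under Ar in subdued light; silica, hexane/CH2Cl2
Reagents that add atoms: 5-bromo-2,2'-bithiophene (6), Brc1ccc(-c2cccs2)s1
Why: The second Corey–Fuchs stage (Li/Br exchange with Fritsch–Buttenberg–Wiechell shift/elimination) gives the dilithium diacetylide, which is transmetallated to zinc and undergoes double Negishi alkynylation; this avoids isolating the volatile diyne, keeps BuLi away from 6, leaves the sp3 stereocentres untouched, and runs far below the Cope rearrangement threshold of cis-dialkynylcyclobutanes.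

## Compound list
| No. | Name | SMILES | Role |
|---|---|---|---|
| 1 | cis-cyclobutane-1,2-dicarboxylic anhydride | O=C1OC(=O)[C@@H]2CC[C@H]12 | starting material |
| 2 | cis-1,2-bis(hydroxymethyl)cyclobutane | OC[C@@H]1CC[C@@H]1CO | intermediate |
| 3 | cis-cyclobutane-1,2-dicarbaldehyde | O=C[C@@H]1CC[C@@H]1C=O | intermediate |
| 4 | carbon tetrabromide | BrC(Br)(Br)Br | starting material |
| 5 | cis-1,2-bis(2,2-dibromovinyl)cyclobutane | BrC(Br)=C[C@@H]1CC[C@@H]1C=C(Br)Br | intermediate |
| 6 | 5-bromo-2,2'-bithiophene | Brc1ccc(-c2cccs2)s1 | starting material |
| 7 | isocardopatine (C24H16S4) | C(#C[C@@H]1CC[C@@H]1C#Cc1ccc(-c2cccs2)s1)c1ccc(-c2cccs2)s1 | target |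

## Summary
Total step count: 4. Longest linear sequence: 4 (1 → 2 → 3 → 5 → 7).

**Steps most likely to fail**
1. **Step 2.** The cis-dialdehyde may epimerise to trans, hydrate or be lost on handling.
   Fallback: never generate the dialdehyde, and homologate one arm at a time.
   - Reduce 1 with NaBH4 to the cis-fused lactone, then with DIBAL-H to the lactol. The lactol is a ring-locked, masked mono-aldehyde.
   - Dibromo-olefinate the lactol, oxidise the freed CH2OH, and perform the second olefination to reach 5.
2. **Step 3.** The double olefination of a crowded, acid- and base-sensitive dialdehyde may stop at mono-olefination or erode the cis geometry.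
   Fallback: switch to Colvin homologation with lithiated TMS-diazomethane (TMSCHN2/LDA, THF, −78 °C). This gives cis-1,2-diethynylcyclobutane directly. Keep it as a solution and carry out a double Sonogashira coupling with 5-iodo-2,2'-bithiophene at room temperature.
3. **Step 4.** The one-pot double acetylide formation and Negishi coupling may give incomplete second coupling or a sluggish reaction with the bromide.
   Fallback: reverse the coupling polarity. Use 5 itself as the electrophile in a Pd-catalysed Stille coupling/dehydrobromination with 5-(tributylstannyl)-2,2'-bithiophene, either directly or via the bis(1-bromoalkyne), to form the internal alkynes.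
   Last resort: triplet-sensitised head-to-head [2+2] photodimerisation of 5-(but-3-en-1-ynyl)-2,2'-bithiophene, followed by chromatographic separation of the cis isomer 7 from the trans isomer.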